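All runs come from a simulation with made-up constants, noise included.

Amounts first, since you want a quick number: winter has the charges of cedar at 55 °C, and by 20.0 min it has lost 60.0% of its substrate and shows 16% ring, which reads as 0.267. That ratio, ring made per substrate lost, the selectivity, divides two amounts gathered over the same minutes, but it still depends on when it is read: at 6.00 min, winter reads only 0.128.

| flask | substrate | activator | temperature | remark | time |
|---|---|---|---|---|---|
| winter | 0.20 M | 0.30 M | 55 °C | run made earlier |  |
| dawn | 0.20 M | 0.42 M | 66 °C | run made earlier |  |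
| midnight | 0.20 M | 0.66 M | 55 °C | run made earlier |  |
| dusk | 0.40 M | 0.30 M | 66 °C | run made earlier |  |
| elm | 0.20 M | 0.300 M (fed, over 25 min) | 60 °C | all else is in the flask from the start; the feed brings no volume worth counting | 30 min |
| maple | 0.20 M | 0.300 M (fed, over 25 min) |  | the addition at 30 °C, then warmed to 60 °C; the feed brings no volume worth counting | 30 min |
| cedar | 0.20 M | 0.300 M (fed, over 2.5 min) | 60 °C | all else is in the flask from the start; the feed brings no volume worth counting | 30 min |
| larch | 0.20 M | 0.300 M |  | everything together at the start at 30 °C, warmed to 60 °C at 25 min | 30 min |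
| ash | 0.20 M (fed, over 25 min) | 0.300 M | 60 °C | all else is in the flask from the start; the feed brings no volume worth counting | 30 min |

| run | time / min | ring / % | substrate / % |
|---|---|---|---|
| winter | 2.50 | 0 | 71 |
| winter | 6.00 | 5 | 61 |
| winter | 12.0 | 10 | 50 |
| winter | 20.0 | 16 | 40 |
| dawn | 10.0 | 15 | 27 |
| dawn | 20.0 | 29 | 12 |
| dawn | 25.0 | 28 | 5 |
| dawn | 40.0 | 32 | 5 |
| midnight | 5.00 | 8 | 37 |
| midnight | 12.0 | 15 | 19 |
| midnight | 25.0 | 28 | 8 |
| midnight | 40.0 | 38 | 5 |
| dusk | 10.0 | 5 | 45 |
| dusk | 20.0 | 6 | 28 |
| dusk | 25.0 | 7 | 23 |
| dusk | 40.0 | 10 | 11 |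

(each reading ± 2 percentage points)

- the flask with the highest amount of ring, in percent of the substrate charged ("all alike" if they lie within 1.5 percentage points) (elm / maple / cedar / larch / ash / all alike)
- final ring, as a percentage of the substrate charged, in elm
- final ring, as a percentage of the substrate charged, in maple
- final ring, as a percentage of the substrate charged, in cedar
- final ring, as a percentage of the substrate charged, in larch
- final ring, as a percentage of the substrate charged, in ash



Your hunch that a slow substrate feed pays has something behind it. At 66 °C and at the same 40.0 min, dawn reads a selectivity of 0.337, while dusk, with twice the substrate, reads 0.112, which is lower, although dawn also carries more activator.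

But ring is selectivity times substrate lost, and the loss comes early. Winter loses its charge at 0.116 min⁻¹ over the first 2.50 min, and at 0.0125 min⁻¹ between 12.0 min and 20.0 min, ten times slower. Since c(activator) starts above c(substrate), I read this as a burst phase: the activator goes out of action within minutes.

So I bet on cedar, whose 2.5 min feed is short against the 30 min run, and I expect ash and elm to lose less substrate. Carrying winter's late fall on to 30 min leaves 30.3% substrate. Leaving aside cedar's extra warmth and holding the selectivity at winter's reading from 20.0 min, that gives cedar 18.6% ring.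

The forecast differs from my bet: it names ash, which “holds substrate low in excess activator”, with elm 16%, maple 9%, cedar 25%, larch 10% and ash 35%.

The most ring stands in cedar, 15.4%, followed by larch 11.7%, elm 10.7%, maple 8.98% and ash 8.12%, and these are the steps:

    substrate + ring → side product (k = 0.290 L mol⁻¹ min⁻¹, Ea = 58.0 kJ mol⁻¹)
    activated form → ring (k = 0.0790 min⁻¹, Ea = 86.0 kJ mol⁻¹)
    substrate + activated form → open dimer (k = 0.720 L mol⁻¹ min⁻¹, Ea = 49.0 kJ mol⁻¹)
    activator ⇌ dormant form (K = 6.80, k = 0.490 min⁻¹, Ea = 102 kJ mol⁻¹, ΔH = −53.0 kJ mol⁻¹)
    substrate + activator → activated form (k = 0.700 L mol⁻¹ min⁻¹, Ea = 53.0 kJ mol⁻¹)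
    (constants at 60 °C)

Ash still holds 56.7% of its substrate at 30.0 min, with a mean c(activator) of 0.0520 M over the first 25 min. The selectivity of cedar at 30.0 min comes to 0.205, lower than the 0.267 read from winter at 20.0 min, while the neighbour of cedar charged with 0.050 M of substrate reaches 0.498, with 35.9% ring.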